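**Retrosynthetic overview**
- Both isovalerates are cut last, back to the phenol / primary alcohol 13, whose phenol is carried through the route as an allyl ether.
- The strategy rests on the oxirane carbon C2: it bears the aryl ring, the ring oxygen, the oxirane CH2 and the CH2O-acyl arm. With both arms as CH2OH the stereocenter disappears into the mirror-symmetric 2-arylpropane-1,2,3-triol 9.
- Triol 9 is desymmetrized by catalytic enantioselective monotosylation of one enantiotopic CH2OH; the tosylated arm becomes the oxirane CH2.
- The aryl–C(quaternary) bond comes from adding the aryllithium derived from 4-bromo-3-hydroxybenzaldehyde 1 to the symmetric ketone 4.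
- Ring order: the benzene ring is bought, the temporary dioxane is opened to the triol, and the oxirane is the only ring made, by 3-exo-tet closure directly after the key step.

Key step: step 5

Assumption: the sense of induction of the Cu(OTf)2–bisoxazoline pair with this 2-arylglycerol has to be assigned on a first run (by correlation at the stage of 12). The Ph-BOX enantiomer that furnishes the drawn configuration is the one used.

**Step 1**
Reactants: 1 4-bromo-3-hydroxybenzaldehyde
Product: 2 3-(allyloxy)-4-bromobenzaldehyde
Conditions: allyl bromide (1.2 equiv), K2CO3 (1.5 equiv), DMF, rt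
Reagents that add atoms: allyl bromide C=CCBr
Why: Williamson ether synthesis: the acidic phenoxide is O-alkylated by allyl bromide in an SN2 reaction, and the allyl ether is chosen because it should survive aryllithium chemistry at −78 °C and aqueous acid and can later be removed under nearly neutral palladium catalysis.

**Step 2**
Reactants: 2 3-(allyloxy)-4-bromobenzaldehyde
Product: 3 2-(allyloxy)-1-bromo-4-(dimethoxymethyl)benzene
Conditions: HC(OMe)3 (3 equiv), p-TsOH·H2O (2 mol %), MeOH, rt; Et3N quench
Reagents that add atoms: trimethyl orthoformate COC(OC)OC; methanol CO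
Why: Acid-catalysed acetalisation, driven by the orthoformate as water scavenger, masks the formyl group against n-BuLi and the aryllithium of step 3.

**Step 3**
Reactants: 3 2-(allyloxy)-1-bromo-4-(dimethoxymethyl)benzene; 4 2,2-dimethyl-1,3-dioxan-5-one
Product: 7 5-[2-(allyloxy)-4-(dimethoxymethyl)phenyl]-2,2-dimethyl-1,3-dioxan-5-ol, via aryllithium 5 (not isolated), via lithium alkoxide 6 (not isolated)
Conditions: n-BuLi (1.05 equiv), THF, −78 °C, 20 min; then 4 (1.2 equiv), −78 → −40 °C; H2O quench
Reagents that add atoms: none
Why: Bromine–lithium exchange, faster at −78 °C than any attack on the acetal or the allyl ether, gives an aryllithium stabilised by the ortho oxygen, and its 1,2-addition to the symmetric ketone forms the aryl–C(quaternary) bond without creating a stereocenter, since the two CH2O arms are identical.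

**Step 4**
Reactants: 7 5-[2-(allyloxy)-4-(dimethoxymethyl)phenyl]-2,2-dimethyl-1,3-dioxan-5-ol
Product: 9 3-(allyloxy)-4-(1,2,3-trihydroxypropan-2-yl)benzaldehyde, via aldehyde acetonide 8 (not isolated)
Conditions: 1 M aq. HCl–THF (1:3), rt; NaHCO3 work-up
Reagents that add atoms: water O
Why: Acid-catalysed acetal and ketal hydrolysis: the dimethyl acetal should cleave first and the acetonide second, and the formyl group set free para to the carbinol carbon disfavours benzylic ionisation, so the tertiary alcohol should survive.

**Step 5**
Reactants: 9 3-(allyloxy)-4-(1,2,3-trihydroxypropan-2-yl)benzaldehyde; 10 p-toluenesulfonyl chloride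
Product: 11 (2S)-2-[2-(allyloxy)-4-formylphenyl]-2,3-dihydroxypropyl 4-methylbenzenesulfonate
Conditions: Cu(OTf)2 (10 mol %), Ph-BOX (11 mol %, enantiomer chosen for the configuration of 11), 10 (1.05 equiv), K2CO3 (1.5 equiv), MeCN, 0 °C → rt
Reagents that add atoms: none
Why: Cu(OTf)2 and the bisoxazoline form a chiral divalent copper Lewis acid that binds the triol as a five-membered chelate through the tertiary hydroxyl and one primary hydroxyl; the bound primary OH is acidified, solid K2CO3 removes its proton and the copper alkoxide attacks the sulfur of TsCl with loss of chloride. The closest known reaction type is the copper–bisoxazoline-catalysed enantioselective monosulfonylation of 2-substituted glycerols and of meso-1,2-diols. Only an O–S bond is formed and no ring is closed. The carbinol carbon becomes the only stereocenter because the two enantiotopic CH2OH arms are told apart, and the controlling element is the twofold-symmetric ligand, whose phenyl groups let only one of the two diastereomeric chelates present its alkoxide to TsCl, so that the choice of ligand antipode fixes the (S) configuration, in which the sulfonylated arm is the future oxirane CH2. The step needs enantiotopic-group selectivity (catalyst), primary-over-tertiary selectivity (the hindered tertiary benzylic OH only anchors the metal), mono-over-bis selectivity (near-stoichiometric TsCl, and any second sulfonylation should fall mainly on the minor enantiomer, whose free arm is the one the catalyst prefers) and chemoselectivity (phenol blocked as the allyl ether, formyl group inert to TsCl). The two arms are sterically and electronically identical, so nothing in the substrate opposes the catalyst.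

**Step 6**
Reactants: 11 (2S)-2-[2-(allyloxy)-4-formylphenyl]-2,3-dihydroxypropyl 4-methylbenzenesulfonate
Product: 12 3-(allyloxy)-4-[(2S)-2-(hydroxymethyl)oxiran-2-yl]benzaldehyde
Conditions: K2CO3 (1.5 equiv), MeOH, 0 °C, short reaction time
Reagents that add atoms: none
Why: Intramolecular Williamson etherification: the tertiary alkoxide displaces the primary tosylate in a 3-exo-tet closure at the CH2 carbon, so no bond to the stereocenter is made or broken and the configuration is retained; a Payne-type epoxide migration of the product is degenerate and returns the same enantiomer (inversion at the quaternary carbon is offset by the exchange of the two arms), so the cold, short treatment serves only to suppress methanolysis of the benzylic oxirane.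

**Step 7**
Reactants: 12 3-(allyloxy)-4-[(2S)-2-(hydroxymethyl)oxiran-2-yl]benzaldehyde
Product: 13 3-hydroxy-4-[(2S)-2-(hydroxymethyl)oxiran-2-yl]benzaldehyde
Conditions: Pd(PPh3)4 (5 mol %), PhNHMe (1.5 equiv), degassed THF, rt; volatiles removed cold, crude used at once
Reagents that add atoms: none
Why: Tsuji–Trost-type deallylation: zerovalent palladium ionises the allyl aryl ether to a π-allyl complex, and N-methylaniline, a weakly basic secondary amine that can neither deprotonate the phenol nor condense irreversibly with the aldehyde, takes up the allyl group, so the phenol is released un-ionised next to the sensitive benzylic oxirane.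

**Step 8**
Reactants: 13 3-hydroxy-4-[(2S)-2-(hydroxymethyl)oxiran-2-yl]benzaldehyde; 14 isovaleric anhydride
Product: 16 [(2R)-2-{4-formyl-2-[(3-methylbutanoyl)oxy]phenyl}oxiran-2-yl]methyl 3-methylbutanoate, via aryl monoester 15 (not isolated)
Conditions: 14 (4 equiv), Et3N (5 equiv), DMAP (0.2 equiv), CH2Cl2, 0 °C; crude 13 added to the premixed acylating solution
Reagents that add atoms: none
Why: DMAP-catalysed (Steglich-type) acyl transfer should esterify the phenol first and the primary alcohol second without touching the stereocenter, the change from (S) to (R) being a CIP priority effect only, and the excess anhydride also caps residual N-methylaniline.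

**Compound list**
1 | 4-bromo-3-hydroxybenzaldehyde | O=Cc1ccc(Br)c(O)c1 | starting material
2 | 3-(allyloxy)-4-bromobenzaldehyde | O=Cc1ccc(Br)c(OCC=C)c1 | intermediate
3 | 2-(allyloxy)-1-bromo-4-(dimethoxymethyl)benzene | COC(OC)c1ccc(Br)c(OCC=C)c1 | intermediate
4 | 2,2-dimethyl-1,3-dioxan-5-one | CC1(C)OCC(=O)CO1 | starting material
5 | [2-(allyloxy)-4-(dimethoxymethyl)phenyl]lithium | COC(OC)c1ccc([Li])c(OCC=C)c1 | intermediate
6 | lithium 5-[2-(allyloxy)-4-(dimethoxymethyl)phenyl]-2,2-dimethyl-1,3-dioxan-5-olate | COC(OC)c1ccc(C2(O[Li])COC(C)(C)OC2)c(OCC=C)c1 | intermediate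
7 | 5-[2-(allyloxy)-4-(dimethoxymethyl)phenyl]-2,2-dimethyl-1,3-dioxan-5-ol | COC(OC)c1ccc(C2(O)COC(C)(C)OC2)c(OCC=C)c1 | intermediate
8 | 3-(allyloxy)-4-(5-hydroxy-2,2-dimethyl-1,3-dioxan-5-yl)benzaldehyde | O=Cc1ccc(C2(O)COC(C)(C)OC2)c(OCC=C)c1 | intermediate
9 | 3-(allyloxy)-4-(1,2,3-trihydroxypropan-2-yl)benzaldehyde (achiral) | OCC(O)(CO)c1ccc(C=O)cc1OCC=C | intermediate
10 | p-toluenesulfonyl chloride | Cc1ccc(S(=O)(=O)Cl)cc1 | starting material
11 | (2S)-2-[2-(allyloxy)-4-formylphenyl]-2,3-dihydroxypropyl 4-methylbenzenesulfonate | OC[C@@](O)(c1ccc(C=O)cc1OCC=C)COS(=O)(=O)c1ccc(C)cc1 | intermediate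
12 | 3-(allyloxy)-4-[(2S)-2-(hydroxymethyl)oxiran-2-yl]benzaldehyde | OC[C@@]1(c2ccc(C=O)cc2OCC=C)CO1 | intermediate
13 | 3-hydroxy-4-[(2S)-2-(hydroxymethyl)oxiran-2-yl]benzaldehyde | OC[C@@]1(c2ccc(C=O)cc2O)CO1 | intermediate
14 | isovaleric (3-methylbutanoic) anhydride | CC(C)CC(=O)OC(=O)CC(C)C | starting material
15 | 5-formyl-2-[(2S)-2-(hydroxymethyl)oxiran-2-yl]phenyl 3-methylbutanoate | OC[C@@]1(c2ccc(C=O)cc2OC(=O)CC(C)C)CO1 | intermediate
16 | [(2R)-2-{4-formyl-2-[(3-methylbutanoyl)oxy]phenyl}oxiran-2-yl]methyl 3-methylbutanoate | CC(C)CC(=O)OC[C@@]1(c2ccc(C=O)cc2OC(=O)CC(C)C)CO1 | target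

**Step count**
Total: 8 steps. Longest linear sequence: 8 steps (1 → 16); 4, 10 and 14 are bought.

**Steps most likely to fail**

1. Step 5. The catalyst may discriminate the two enantiotopic arms poorly when the carbinol carbon carries an ortho-alkoxyaryl group, or sulfonylation may run on to the bis-tosylate. The fallback replaces copper catalysis by enzymatic desymmetrization; it sets out from 9 and comes back at 12. Triol 9 is acetylated with vinyl acetate and an immobilised lipase (Candida antarctica lipase B or Burkholderia cepacia lipase, chosen by screening so that the arm that is to remain CH2OH is acylated) to give (2R)-2-[2-(allyloxy)-4-formylphenyl]-2,3-dihydroxypropyl acetate F1. The remaining primary hydroxyl is tosylated without delay (10, pyridine, CH2Cl2, 0 °C), so that 1,3-acetyl migration, which would racemise, is forestalled; this gives (2S)-3-(acetyloxy)-2-[2-(allyloxy)-4-formylphenyl]-2-hydroxypropyl 4-methylbenzenesulfonate F2. K2CO3 in MeOH at 0 °C then removes the acetate and closes the oxirane to give 12.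

2. Step 7 (with the handling of 13 into step 8). The liberated ortho-hydroxyl may trigger opening of the benzylic oxirane, by cyclisation onto the oxirane CH2 or by quinone-methide-type ionisation, before it is acylated. The fallback never releases the phenol; it sets out from 12 and comes back at 16. The primary alcohol of 12 is esterified first (14, Et3N, DMAP, CH2Cl2, 0 °C) to give [(2R)-2-[2-(allyloxy)-4-formylphenyl]oxiran-2-yl]methyl 3-methylbutanoate F3. Hydrostannolysis catalysed by Pd(PPh3)4 with Bu3SnH (CH2Cl2, rt) converts the allyl ether into the neutral stannyl ether [(2R)-2-{4-formyl-2-[(tributylstannyl)oxy]phenyl}oxiran-2-yl]methyl 3-methylbutanoate F4 with loss of propene. Once the hydride is consumed, isovaleryl chloride is added to the same flask and acylates the Sn–O bond to give 16.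

3. Step 3. Proton transfer from the enolisable ketone 4 to the aryllithium may outrun 1,2-addition and return the debrominated arene. The fallback changes the three-carbon partner; it sets out from 3 and comes back at 9. Aryllithium 5, generated as in step 3, is transmetalated with MgBr2·OEt2 (THF, −78 → −20 °C) to [2-(allyloxy)-4-(dimethoxymethyl)phenyl]magnesium bromide F5. F5 is added to 1,3-dichloroacetone, a ketone that takes up aryl Grignard reagents readily, to give 2-[2-(allyloxy)-4-(dimethoxymethyl)phenyl]-1,3-dichloropropan-2-ol F6. Hot aqueous Na2CO3 in dioxane exchanges both chlorides for hydroxyl (the classical dichlorohydrin-to-glycerol hydrolysis) to give 2-[2-(allyloxy)-4-(dimethoxymethyl)phenyl]propane-1,2,3-triol F7. Dilute aqueous HCl in THF then unmasks the aldehyde to give 9.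

**Further compounds**
F1 | step 5 | (2R)-2-[2-(allyloxy)-4-formylphenyl]-2,3-dihydroxypropyl acetate | CC(=O)OC[C@@](O)(c1ccc(C=O)cc1OCC=C)CO
F2 | step 5 | (2S)-3-(acetyloxy)-2-[2-(allyloxy)-4-formylphenyl]-2-hydroxypropyl 4-methylbenzenesulfonate | CC(=O)OC[C@@](O)(c1ccc(C=O)cc1OCC=C)COS(=O)(=O)c1ccc(C)cc1
F3 | step 7 | [(2R)-2-[2-(allyloxy)-4-formylphenyl]oxiran-2-yl]methyl 3-methylbutanoate | CC(C)CC(=O)OC[C@@]1(c2ccc(C=O)cc2OCC=C)CO1
F4 | step 7 | [(2R)-2-{4-formyl-2-[(tributylstannyl)oxy]phenyl}oxiran-2-yl]methyl 3-methylbutanoate | CC(C)CC(=O)OC[C@@]1(c2ccc(C=O)cc2O[Sn](CCCC)(CCCC)CCCC)CO1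
F5 | step 3 | [2-(allyloxy)-4-(dimethoxymethyl)phenyl]magnesium bromide | COC(OC)c1ccc([Mg]Br)c(OCC=C)c1
F6 | step 3 | 2-[2-(allyloxy)-4-(dimethoxymethyl)phenyl]-1,3-dichloropropan-2-ol | COC(OC)c1ccc(C(O)(CCl)CCl)c(OCC=C)c1
F7 | step 3 | 2-[2-(allyloxy)-4-(dimethoxymethyl)phenyl]propane-1,2,3-triol | COC(OC)c1ccc(C(O)(CO)CO)c(OCC=C)c1
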